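**Remark on the chemistry:** locants are those of the target (ring A: C1–C5, C10; ring B: C5, C6, C7, C8, C9, C20, C10; ring C: C8, C9, C11–C14; lactone: C4–C19(=O)–O–C10). The target descriptors are 4S,5S,7R,10S (7R = 7α, cis to H5). Compounds 1, 4, 9 and 15 are taken as commercial.

Ring C is grown last on a chiral ring A/ring B lactone. Its six atoms come from the C8=C9 alkene of ring B, a diazoacetyl group on C9 (C14, C11) and a siloxyalkyne (C13, C12). One photochemical benzannulation makes C13–C14, C11–C12 and C14–C8: the C11–C12 bond closes a cyclobutenone, which then ring-expands to the arene. The step exploits the contiguous C14(O)–C13(iPr)–C12(O) array of ring C with C11 between C12 and C9: it is delivered as a 2-isopropylresorcinol mono-silyl ether whose free C11–H lies para to the C14 phenol, ready for oxidation to the quinone. The C7 acetate follows by allylic functionalisation.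

Key step: step 9

**Step 1**
Reactants: 1 methyl 3-oxocyclohex-1-ene-1-carboxylate
Product: 3 methyl (S)-1-methyl-3-[(trifluoromethanesulfonyl)oxy]cyclohex-2-ene-1-carboxylate, via methylzinc enolate 2 (not isolated)
Conditions: Me2Zn, (CuOTf)2·C6H6 (2.5 mol %), chiral sulfonate-bearing imidazolinium salt (carbene ligand precursor, 5 mol %), t-BuOMe, −30 °C; then Tf2O, −78 → 0 °C
Reagents that add atoms: dimethylzinc, C[Zn]C; trifluoromethanesulfonic anhydride, O=S(=O)(OS(=O)(=O)C(F)(F)F)C(F)(F)F
Why: Copper–carbene-catalysed asymmetric conjugate addition of Me2Zn to the β-carboxylate-substituted enone should set the quaternary C4 as S (ligand enantiomer chosen accordingly), and O-triflation of the regiodefined zinc enolate locks the double bond at C5=C10, which enolisation of the free ketone would not do.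

**Step 2**
Reactants: 3 alkenyl triflate; 4 2-(2-bromoethyl)-2-methyl-1,3-dioxolane
Product: 6 methyl (S)-1-methyl-3-[2-(2-methyl-1,3-dioxolan-2-yl)ethyl]cyclohex-2-ene-1-carboxylate, via alkylzinc bromide 5 (not isolated)
Conditions: 4, Zn dust, LiCl, THF, 45 °C; then 3, PdCl2(dppf) (5 mol %), THF, 50 °C
Reagents that add atoms: zinc, [Zn] (zinc of intermediate 5 only)
Why: Negishi cross-coupling of the alkenyl triflate with the primary alkylzinc reagent installs C20, C9, C14 and C11 (ketone masked as dioxolane) without touching C4 or moving the C5=C10 double bond.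

**Step 3**
Reactants: 6 ester
Product: 7 (S)-1-methyl-3-[2-(2-methyl-1,3-dioxolan-2-yl)ethyl]cyclohex-2-ene-1-carboxylic acid
Conditions: LiOH·H2O, THF/MeOH/H2O, 60 °C; then cold 1 M HCl to pH 4
Reagents that add atoms: lithium hydroxide, [Li+].[OH-]
Why: Saponification of the hindered methyl ester, whose α-carbon carries no hydrogen so that neither epimerisation nor double-bond migration is possible, frees the acid, and brief cold acidification keeps the dioxolane.

**Step 4**
Reactants: 7 acid
Product: 8 (1R,5S,8R)-8-iodo-1-methyl-5-[2-(2-methyl-1,3-dioxolan-2-yl)ethyl]-6-oxabicyclo[3.2.1]octan-7-one (iodine on the one-carbon bridge C5, anti to the lactone bridge)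
Conditions: I2, NaHCO3, MeCN/H2O, 0 °C → rt, dark
Reagents that add atoms: iodine, II
Why: Iodolactonisation of the β,γ-unsaturated acid: the C4 carboxylate attacks the more substituted carbon C10 of the iodonium ion from its own face (γ-lactone, 5-endo mode), which sets C10 cis to C19 by intramolecular delivery and places iodine on C5 anti to the new C–O bond.

**Step 5**
Reactants: 8 iodolactone; 9 acrolein
Product: 10 3-{(1S,5S,8S)-1-methyl-5-[2-(2-methyl-1,3-dioxolan-2-yl)ethyl]-7-oxo-6-oxabicyclo[3.2.1]octan-8-yl}propanal (side chain syn to the lactone bridge)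
Conditions: acrolein (excess), Bu3SnH (slow addition), AIBN (cat.), PhH, 80 °C
Reagents that add atoms: none
Why: Giese radical addition: the secondary C5 radical, flanked by two quaternary carbons, should add to acrolein on the face syn to the hydrogen-free lactone bridge because the other face is shielded by the axial hydrogens on C1 and C3, which puts C6 equatorial on ring A and H5 anti to the lactone as in the target.

**Step 6**
Reactants: 10 aldehyde
Product: 12 tricyclic enone (4S,5S,10S): ring A bridged by the C4–C19(=O)–O–C10 γ-lactone and trans-fused at C5–C10 to the ring B cycloheptene C8=C9, acetyl group on C9, via keto aldehyde 11 (not isolated)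
Conditions: 1 M HCl, THF, rt; then KOH, MeOH/H2O, 0 °C → rt; work-up with 1 M HCl
Reagents that add atoms: water, O
Why: Ketal hydrolysis unmasks the methyl ketone, and hydroxide-mediated intramolecular aldol condensation (C9 enolate onto the C8 aldehyde, then E1cB dehydration) closes ring B as the conjugated 1-acetylcycloheptene, the methyl-side enolate having no accessible ring size and the aldol steps being reversible.

**Step 7**
Reactants: 12 tricyclic enone
Product: 14 diazo ketone (4S,5S,10S): as 12 with the acetyl group converted into diazoacetyl, C9–C14(=O)–C11H=N2, via trifluoroacetyl diketone 13 (not isolated)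
Conditions: LiN(SiMe3)2, THF, −78 °C; CF3CO2CH2CF3, −78 °C; then MeSO2N3, Et3N, H2O (1 equiv), MeCN, rt
Reagents that add atoms: 2,2,2-trifluoroethyl trifluoroacetate, O=C(OCC(F)(F)F)C(F)(F)F (trifluoroacetyl group of intermediate 13 only); methanesulfonyl azide, CS(=O)(=O)N=[N+]=[N-]
Why: Detrifluoroacetylative diazo transfer (Regitz type): kinetic α′-enolisation of the methyl ketone, Claisen trifluoroacetylation and diazo transfer with loss of the trifluoroacetyl group give the α′-diazo enone, the lactone being inert because C4 carries no hydrogen.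

**Step 8**
Reactants: 15 ethyl isobutyrate
Product: 17 3-methyl-1-(triisopropylsilyloxy)but-1-yne, via lithium ynolate 16 (not isolated)
Conditions: CH2Br2, lithium 2,2,6,6-tetramethylpiperidide (2.2 equiv, from the amine and n-BuLi), THF, −78 °C; n-BuLi, −78 → 0 °C; i-Pr3SiCl, −78 °C → rt
Reagents that add atoms: dibromomethane, BrCBr; chlorotriisopropylsilane, CC(C)[Si](Cl)(C(C)C)C(C)C; n-butyllithium, [Li]CCCC (lithium of intermediate 16 only)
Why: Kowalski ester homologation: addition of LiCHBr2 to the ester, enolisation, bromine–lithium exchange and 1,2-shift of the isopropyl group give the lithium ynolate, which the bulky chlorosilane silylates on oxygen.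

**Step 9**
Reactants: 14 diazo ketone; 17 siloxyalkyne
Product: 22 (4S,5S,10S)-14-hydroxy-12-(triisopropylsilyloxy)icetexa-8,11,13-trien-19,10-olide, via vinylketene 18 (not isolated), via cyclobutenone 19 (not isolated), via dienylketene 20 (not isolated), via cyclohexadienone 21 (not isolated)
Conditions: 17 (1.5–2 equiv), hν (254 nm, Vycor), ClCH2CH2Cl, rt; then 80 °C
Reagents that add atoms: none
Why: Irradiation triggers a Wolff rearrangement (C9 migrates from C14 to the diazo carbon C11 with loss of N2) to vinylketene 18; the nucleophilic C13 of the siloxyalkyne adds to the ketene carbon C14 and the resulting enolate carbon C11 closes onto the siloxy-stabilised cation at C12, so the C11–C12 bond completes cyclobutenone 19 (stepwise polar [2+2]). On heating, 19 undergoes 4π-electrocyclic opening to dienylketene 20, ring C closes by thermal disrotatory 6π-electrocyclisation between C14 and C8, and dienone 21 tautomerises to the phenol. The closest known reaction type is the Danheiser benzannulation in its diazo ketone/siloxyalkyne version, established for 1-(diazoacetyl)cycloalkenes, of which 14 is the seven-membered homologue. The stereocentres formed at C11 (in 19) and C8 (in 21) are transient and vanish on aromatisation, and C4, C5 and C10 are remote from all bond changes. The selectivity needed is regiochemical (iPr on C13 next to the C14 phenol, silyloxy on C12 next to C11–H) and is secured by the polarisation of both partners, since only the oxygen-bearing alkyne carbon can become the cationic centre and only the ketene carbonyl carbon the electrophile. Only the dienylketene isomer with the cycloheptenyl group turned inward can cyclise, but opening of 19 is reversible, so the material should funnel to 22.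

**Step 10**
Reactants: 22 phenol
Product: 23 (4S,5S,10S)-12-(triisopropylsilyloxy)icetexa-8,12-diene-11,14-dion-19,10-olide
Conditions: (KSO3)2NO, KH2PO4 buffer, acetone/H2O, rt
Reagents that add atoms: potassium nitrosodisulfonate (Fremy's salt), [K+].[K+].[O]N(S(=O)(=O)[O-])S(=O)(=O)[O-]
Why: Teuber oxidation: the hindered C14 phenol, whose only free position is the para carbon C11, is oxidised to the 11,14-para-quinone while the silyl ether on C12 stays as protection of the enolic oxygen against electrophilic bromine in the next step.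

**Step 11**
Reactants: 23 siloxyquinone
Product: 24 (4S,5S,7R,10S)-7α-bromo-12-(triisopropylsilyloxy)icetexa-8,12-diene-11,14-dion-19,10-olide
Conditions: N-bromosuccinimide, AIBN (cat.), PhCF3, 80 °C
Reagents that add atoms: N-bromosuccinimide, O=C1CCC(=O)N1Br
Why: Wohl–Ziegler bromination: hydrogen abstraction should occur at C7 (allylic to C8=C9, vinylogous to the C11 carbonyl) rather than at C20 (neopentyl, next to quaternary C10 and deactivated by its C–O bond) or at the isopropyl methine (held in the ring plane between two ortho substituents), and bromine is expected to enter along the pseudo-axial α trajectory of the ring B chair.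

**Step 12**
Reactants: 24 bromide
Product: 25 (4S,5S,7R,10S)-7α-acetoxy-12-(triisopropylsilyloxy)icetexa-8,12-diene-11,14-dion-19,10-olide
Conditions: AgOAc, AcOH, rt → 40 °C, dark
Reagents that add atoms: silver acetate, CC(=O)[O-].[Ag+]
Why: Silver-assisted acetolysis (SN1-type substitution through the silver-bound ion pair): acetate should enter pseudo-axially on the α face so that the new C7–O bond (7R) avoids allylic 1,3-strain with the C14 carbonyl, the arrangement that is also favoured thermodynamically.

**Step 13**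
Reactants: 25 silyl ether
Product: 26 7α-acetoxy-6,7-dihydroicetexone (target)
Conditions: HF·pyridine, THF/pyridine, 0 °C
Reagents that add atoms: none
Why: Fluoride cleavage of the vinylogous silyl ester under buffered acidic conditions releases the 12-hydroxy-para-quinone without touching the C7 acetate or the lactone.

**Compound list**

1 | methyl 3-oxocyclohex-1-ene-1-carboxylate | COC(=O)C1=CC(=O)CCC1 | starting material
2 | methyl (S)-1-methyl-3-[(methylzincio)oxy]cyclohex-2-ene-1-carboxylate (methylzinc enolate) | C[Zn]OC1=C[C@@](C)(C(=O)OC)CCC1 | intermediate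
3 | methyl (S)-1-methyl-3-[(trifluoromethanesulfonyl)oxy]cyclohex-2-ene-1-carboxylate | O=S(=O)(OC1=C[C@@](C)(C(=O)OC)CCC1)C(F)(F)F | intermediate
4 | 2-(2-bromoethyl)-2-methyl-1,3-dioxolane | CC1(CCBr)OCCO1 | starting material
5 | [2-(2-methyl-1,3-dioxolan-2-yl)ethyl]zinc bromide | CC1(CC[Zn]Br)OCCO1 | intermediate
6 | methyl (S)-1-methyl-3-[2-(2-methyl-1,3-dioxolan-2-yl)ethyl]cyclohex-2-ene-1-carboxylate | CC1(CCC2=C[C@@](C)(C(=O)OC)CCC2)OCCO1 | intermediate
7 | (S)-1-methyl-3-[2-(2-methyl-1,3-dioxolan-2-yl)ethyl]cyclohex-2-ene-1-carboxylic acid | CC1(CCC2=C[C@@](C)(C(O)=O)CCC2)OCCO1 | intermediate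
8 | (1R,5S,8R)-8-iodo-1-methyl-5-[2-(2-methyl-1,3-dioxolan-2-yl)ethyl]-6-oxabicyclo[3.2.1]octan-7-one | I[C@H]1[C@]2(CCC[C@]1(C)C(=O)O2)CCC3(C)OCCO3 | intermediate
9 | acrolein (prop-2-enal) | C=CC=O | starting material
10 | 3-{(1S,5S,8S)-1-methyl-5-[2-(2-methyl-1,3-dioxolan-2-yl)ethyl]-7-oxo-6-oxabicyclo[3.2.1]octan-8-yl}propanal | O=CCC[C@@H]1[C@]2(CCC[C@]1(C)C(=O)O2)CCC3(C)OCCO3 | intermediate
11 | 3-[(1S,5S,8S)-1-methyl-7-oxo-5-(3-oxobutyl)-6-oxabicyclo[3.2.1]octan-8-yl]propanal (keto aldehyde) | O=CCC[C@@H]1[C@]2(CCC[C@]1(C)C(=O)O2)CCC(C)=O | intermediate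
12 | tricyclic enone (4S,5S,10S): lactone-bridged ring A trans-fused to ring B cycloheptene (C8=C9), acetyl on C9 | CC(=O)C1=CCC[C@@H]2[C@]3(CCC[C@]2(C)C(=O)O3)C1 | intermediate
13 | trifluoroacetyl diketone: 12 carrying COCF3 on the acetyl methyl carbon | O=C(CC(=O)C(F)(F)F)C1=CCC[C@@H]2[C@]3(CCC[C@]2(C)C(=O)O3)C1 | intermediate
14 | diazo ketone (4S,5S,10S): diazoacetyl group on C9 of the ring B cycloheptene | [N-]=[N+]=CC(=O)C1=CCC[C@@H]2[C@]3(CCC[C@]2(C)C(=O)O3)C1 | intermediate
15 | ethyl isobutyrate | CCOC(=O)C(C)C | starting material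
16 | lithium 3-methylbut-1-yn-1-olate (ynolate) | CC(C)C#CO[Li] | intermediate
17 | 3-methyl-1-(triisopropylsilyloxy)but-1-yne | CC(C)C#CO[Si](C(C)C)(C(C)C)C(C)C | intermediate
18 | vinylketene: O=C14=C11H– on C9 of the ring B cycloheptene | O=C=CC1=CCC[C@@H]2[C@]3(CCC[C@]2(C)C(=O)O3)C1 | intermediate
19 | 2-isopropyl-3-(triisopropylsilyloxy)cyclobut-2-enone carrying the ring B cycloheptenyl group on C11 (C11 epimers) | O=C1C(C(C)C)=C(O[Si](C(C)C)(C(C)C)C(C)C)C1C4=CCC[C@@H]2[C@]3(CCC[C@]2(C)C(=O)O3)C4 | intermediate
20 | dienylketene O=C14=C13(iPr)–C12(OSi)=C11H–C9=C8 (C13 and C9 cis about C11=C12) | O=C=C(C(C)C)/C(O[Si](C(C)C)(C(C)C)C(C)C)=C\C4=CCC[C@@H]2[C@]3(CCC[C@]2(C)C(=O)O3)C4 | intermediate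
21 | cyclohexa-2,4-dienone tautomer of 22 (sp3 C8, either configuration) | C1C[C@@H]2[C@]3(CCC[C@]2(C)C(=O)O3)CC2=CC(O[Si](C(C)C)(C(C)C)C(C)C)=C(C(C)C)C(=O)C21 | intermediate
22 | (4S,5S,10S)-14-hydroxy-12-(triisopropylsilyloxy)icetexa-8,11,13-trien-19,10-olide | C1C[C@@H]2[C@]3(CCC[C@]2(C)C(=O)O3)Cc2cc(O[Si](C(C)C)(C(C)C)C(C)C)c(C(C)C)c(O)c21 | intermediate
23 | (4S,5S,10S)-12-(triisopropylsilyloxy)icetexa-8,12-diene-11,14-dion-19,10-olide | C1C[C@@H]2[C@]3(CCC[C@]2(C)C(=O)O3)CC2=C1C(=O)C(C(C)C)=C(O[Si](C(C)C)(C(C)C)C(C)C)C2=O | intermediate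
24 | (4S,5S,7R,10S)-7α-bromo-12-(triisopropylsilyloxy)icetexa-8,12-diene-11,14-dion-19,10-olide | Br[C@@H]1C[C@@H]2[C@]3(CCC[C@]2(C)C(=O)O3)CC2=C1C(=O)C(C(C)C)=C(O[Si](C(C)C)(C(C)C)C(C)C)C2=O | intermediate
25 | (4S,5S,7R,10S)-7α-acetoxy-12-(triisopropylsilyloxy)icetexa-8,12-diene-11,14-dion-19,10-olide | CC(=O)O[C@@H]1C[C@@H]2[C@]3(CCC[C@]2(C)C(=O)O3)CC2=C1C(=O)C(C(C)C)=C(O[Si](C(C)C)(C(C)C)C(C)C)C2=O | intermediate
26 | 7α-acetoxy-6,7-dihydroicetexone (4S,5S,7R,10S) | CC(=O)O[C@@H]1C[C@@H]2[C@]3(CCC[C@]2(C)C(=O)O3)CC2=C1C(=O)C(C(C)C)=C(O)C2=O | target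

**Step count:** 13 steps in total; longest linear sequence 12 (steps 1–7 and 9–13); step 8 is a one-step side branch.

**Steps most likely to fail**

Step 12. Acetate may enter from both faces of C7, or HBr may be lost to the 6,7-alkene. The fallback sets out from 24 and returns at 25. Silver-assisted hydrolysis (AgOTf, aqueous acetone) should give the epimeric C7 alcohols F1. Dess–Martin periodinane should oxidise them to the C7 ketone F2. Reagent-controlled Corey–Bakshi–Shibata reduction ((S)-2-methyl-CBS-oxazaborolidine, catecholborane, −78 °C, air on work-up to restore the quinone) should give the 7α-carbinol F3. Ac2O, DMAP and pyridine then give 25.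

Step 9. The photochemical Wolff stage may be inefficient, or the phenol may undergo secondary photochemistry before the thermal stage. The fallback sets out from 14 and returns at 22, generating the same vinylketene thermally. Silver-catalysed Wolff rearrangement in water (PhCO2Ag, Et3N, dioxane/H2O) should give the homologous acid F4. (COCl)2 with catalytic DMF gives the acid chloride F5. Dehydrochlorination with Et3N in the presence of 17 at rt should give cyclobutenone 19, now isolated, and heating in toluene at 110 °C converts it into 22.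

Step 5. The hindered C5 radical may be reduced by the stannane before it adds, or acrolein may polymerise. The fallback sets out from 8 and returns at 10. Keck allylation (allyltributylstannane, AIBN, PhH, 80 °C), a chain with no hydride donor, should deliver the allyl lactone F6 with the same facial preference. Hydroboration–oxidation (9-BBN, then NaBO3·4H2O) gives the primary alcohol F7, and Dess–Martin periodinane gives 10.

**Further compounds**

F1 | step 12 | (4S,5S,10S)-7-hydroxy-12-(triisopropylsilyloxy)icetexa-8,12-diene-11,14-dion-19,10-olide (C7 epimers) | OC1C[C@@H]2[C@]3(CCC[C@]2(C)C(=O)O3)CC2=C1C(=O)C(C(C)C)=C(O[Si](C(C)C)(C(C)C)C(C)C)C2=O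
F2 | step 12 | (4S,5S,10S)-12-(triisopropylsilyloxy)icetexa-8,12-diene-7,11,14-trion-19,10-olide | O=C1C[C@@H]2[C@]3(CCC[C@]2(C)C(=O)O3)CC2=C1C(=O)C(C(C)C)=C(O[Si](C(C)C)(C(C)C)C(C)C)C2=O
F3 | step 12 | (4S,5S,7R,10S)-7α-hydroxy-12-(triisopropylsilyloxy)icetexa-8,12-diene-11,14-dion-19,10-olide | O[C@@H]1C[C@@H]2[C@]3(CCC[C@]2(C)C(=O)O3)CC2=C1C(=O)C(C(C)C)=C(O[Si](C(C)C)(C(C)C)C(C)C)C2=O
F4 | step 9 | homologous acid: carboxymethyl group (C11H2–C14O2H) on C9 of the ring B cycloheptene of the tricyclic lactone | OC(=O)CC1=CCC[C@@H]2[C@]3(CCC[C@]2(C)C(=O)O3)C1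
F5 | step 9 | acid chloride of F4 | ClC(=O)CC1=CCC[C@@H]2[C@]3(CCC[C@]2(C)C(=O)O3)C1
F6 | step 5 | (1S,5S,8S)-1-methyl-5-[2-(2-methyl-1,3-dioxolan-2-yl)ethyl]-8-(prop-2-enyl)-6-oxabicyclo[3.2.1]octan-7-one | C=CC[C@@H]1[C@]2(CCC[C@]1(C)C(=O)O2)CCC3(C)OCCO3
F7 | step 5 | (1S,5S,8S)-8-(3-hydroxypropyl)-1-methyl-5-[2-(2-methyl-1,3-dioxolan-2-yl)ethyl]-6-oxabicyclo[3.2.1]octan-7-one | OCCC[C@@H]1[C@]2(CCC[C@]1(C)C(=O)O2)CCC3(C)OCCO3
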